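Which flask holds the most monomer in chains after 30 min? I started from the fraction left, not the fraction made.

| setting | blue | ochre | red | north-east | north-west | south | east |
|---|---|---|---|---|---|---|---|
| free monomer | 0.20 M | 0.20 M | 0.10 M | 0.20 M | 0.20 M | 0.20 M | 0.20 M |
| initiator | 0.67 mM | 1.5 mM | 1 mM | 1.0 mM | 1.0 mM | 1.0 mM | 1.0 mM |
| temperature | 70 °C | 112 °C | 70 °C | 150 °C | 75 °C | 125 °C | 100 °C |
| remark | run made earlier | run made earlier | run made earlier |  |  |  |  |
| time |  |  |  | 30 min | 30 min | 30 min | 30 min |

| blue: time / min | blue: monomer in chains / % | ochre: time / min | ochre: monomer in chains / % | red: time / min | red: monomer in chains / % |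
|---|---|---|---|---|---|
| 120 | 9 | 8.00 | 20 | 120 | 9 |
| 300 | 18 | 20.0 | 31 | 300 | 19 |
| 600 | 26 | 50.0 | 17 | 600 | 32 |
| 1200 | 33 | 120 | 0 | 1200 | 33 |

(each reading ± 2 percentage points)

- which flask leads in amount of monomer in chains, in percent of the free monomer charged ("all alike" within 1.5 percentage points) (north-east / north-west / south / east / all alike)
- how much monomer in chains is there at the end, in percent of the free monomer charged: north-east
- how much monomer in chains is there at the end, in percent of the free monomer charged: north-west
- how much monomer in chains is there at the end, in percent of the free monomer charged: south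
- how much monomer in chains is there at the end, in percent of the free monomer charged: east

- a reading or a percentage of monomer in chains counts all its forms, free or not

The ochre run lost its chains, so I read their decay in two ways. From 20.0 min to 50.0 min its readings gave a lifetime of 49.9 min. From 50.0 min to 120 min, with the zero reading taken as one scatter, 2 percentage points, they gave 32.7 min. The two parted. I suspected the earlier span, since ochre had gained faster at first than it lost later, and fresh chains may still have been arriving. So I kept the later figure as the chain lifetime, the time in which the fraction of chains left falls by the natural factor, at the ochre temperature.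

For temperature I used the fraction of free monomer left at the first reading. It gave a pseudo-first-order constant of 7.86 × 10⁻⁴ min⁻¹ for blue and 0.0279 min⁻¹ for ochre. Read this way, with no correction for initiator, rates doubled every 8.16 K. Ochre held more initiator than blue, so that figure was rough. Blue and red shared a first reading, 9%, but a scatter of 2 points meant this could not show that initiator had no effect, and red also held less free monomer.

In my reckoning, east made 26.1%. Its lifetime was 90.7 min. Chains made on average at half time kept 84.8%, which left 22.1%. North-west made 3.54%. South had a lifetime of 10.8 min, shorter than the time. I chose east.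

The forecast also chose east, with 0.5% for north-east, 4% for north-west, 7% for south and 23% for east. Its grounds were that “Hot chains therefore form quickly but do not last”. Its lifetime, near 50 min, was longer than mine.

The flasks gave 0% in north-east, 4.04% in north-west, 4.86% in south and 23.1% in east, so east led.

    free monomer + monomer in chains ⇌ idle adduct, settled at all times (K = 3.50 M⁻¹, ΔH = −49.0 kJ mol⁻¹)
    free monomer + growing radical → monomer in chains + growing radical, rate k2*[growing radical]*[free monomer] (k = 2600 M⁻¹ s⁻¹, Ea = 46.0 kJ mol⁻¹)
    free monomer + initiating radical → growing radical + monomer in chains (k = 51000 M⁻¹ s⁻¹, Ea = 39.0 kJ mol⁻¹)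
    monomer in chains → over-reaction product B (k = 1.10 × 10⁻⁷ s⁻¹, Ea = 129 kJ mol⁻¹)
    monomer in chains → over-reaction product A (k = 2.90 × 10⁻⁴ s⁻¹, Ea = 107 kJ mol⁻¹)
    2 growing radical → dead chain (k = 4.00 × 10⁷ M⁻¹ s⁻¹, Ea = 19.0 kJ mol⁻¹)
    initiator → 2 initiating radical (k = 2.70 × 10⁻⁴ s⁻¹, Ea = 118 kJ mol⁻¹)
    (constants at 100 °C)

Taking away the step from monomer in chains to over-reaction product A raised north-east from 0% to 47.5%, about half of what was missing. In east, monomer in chains stood at 83.0% of itself plus over-reaction product A, against the 84.8% from the lifetime. The neighbour flask, north-east repeated at 135 °C, had a scaled lifetime of 4.63 min. Applied to its 56.8% of over-reaction product A, that lifetime gave 0.0872%, and the flask held 0.137%.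

(The readings stem from a simulated flask with made-up constants; noise was put on by code.)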